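At the start of any of these flasks Z cannot form: the step that makes it needs G, and the charge holds Q and J, with no G among them.

    Q + G → G + Z (k1 = 14 L mol⁻¹ min⁻¹, Ea1 = 51.0 kJ mol⁻¹)
    Q → L (k2 = 9.0 × 10⁻⁴ min⁻¹, Ea2 = 91.0 kJ mol⁻¹)
    Q → E (k3 = 4.2 × 10⁻⁴ min⁻¹, Ea3 = 96.0 kJ mol⁻¹)
    J → G (k4 = 0.0075 min⁻¹, Ea4 = 88.0 kJ mol⁻¹)
    (constants at 25 °C)

| setting | north-east | east | south-west | north |
|---|---|---|---|---|
| Q | 40 mM | 40 mM | 40 mM | 40 mM |
| J | 0.12 mM | 0.12 mM | 0.12 mM | 0.12 mM |
| temperature | −5 °C | 25 °C | −20 °C | 10 °C |
| time | 30 h | 30 h | 30 h | 30 h |

- constants are those at 25 °C; use the activation energies for any other temperature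

1. the flask that comes out highest in share of Z in all that became Z or L or E, or "all alike" when all lie within 1.5 percentage points (north-east / east / south-west / north / all alike)
2. share of Z in all that became Z or L or E, north-east
3. share of Z in all that became Z or L or E, east
4. share of Z in all that became Z or L or E, south-west
5. share of Z in all that became Z or L or E, north

J is the reagent charged in the smaller amount, and its balance is short: [J] + [G] stays at 0.12 mM, while [G] rises first-order from zero. Arrhenius scaling down to −20 °C gives, for south-west, 0.361 L mol⁻¹ min⁻¹ for the Z step, 1.75 × 10⁻⁶ min⁻¹ for the L and E steps together, and 1.36 × 10⁻⁵ min⁻¹ for the release of G from J. Two numbers then seem not to go together. With [G] taken at the full 0.12 mM, the constants favour Z over L plus E by 24.8 to one in south-west and by 1.27 to one in east, so south-west looks the better flask. But J in south-west has a half-life of 35.3 d, longer than the 30 h of the run.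

For south-west the full [G] is therefore not the value to use. The routes to Z, L and E each run in proportion to [Q], so while [Q] holds nearly constant, their products stand in a simple proportion. Integrating the rise of [G] gives a time-mean of 0.00146 mM in south-west. The run ratio, which is the Z constant times mean [G] divided by the summed L and E constants, a selectivity factor averaged over the run, comes to 0.302. This reckoning puts the loss of Q at 0.410% and commits to a share of 23.2% in south-west. It stops there: in east the L and E steps reach a first-order exponent of 2.38, and [Q] in east does not stay nearly constant.

The forecast, holding that “the share peaks at an intermediate temperature”, gives 48.9% north-east, 48.2% east, 23.2% south-west and 61.4% north, with north highest.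

The flask that comes out highest is north at 61.4%, with 48.9% north-east, 48.2% east and 23.2% south-west, the last a run ratio of 0.302. At 30.0 h south-west holds G at 2.42% of the catalyst charged and J at 97.6%. Read at 3.0 d instead, with amounts and temperature held, south-west has a run ratio reckoned at 0.716, a share of 41.7%, and that reading stands at 41.7%.

The numbers are those of an exercise; the result is computed.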